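**Retrosynthetic overview**
1. Both indole rings are bought intact: 6-bromoindole (1), which is C3-acetylated to methyl ketone 2, and 6-bromoindole-3-carboxaldehyde (3).
2. Key disconnection: all four C–N bonds of the imidazole, back to ammonia, aldehyde 3 (imidazole C2) and the 1,2-dicarbonyl compound 4 (imidazole C4–C5); 4 is unmasked in the same flask from 2 by oxidation of the methyl group.
3. Ring order: the indoles are present from the start; the imidazole is the only ring formed, in the last step, giving nortopsentin A (5).

Assumption: nortopsentin A has no stereocentre (it is achiral), so there is no enantiomer to control; the 4-aryl-1H tautomer drawn is in fast equilibrium with the 5-aryl tautomer, and 3 is taken as a catalogue starting material.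

**Route**

Step 1
Reactants: 1 6-bromo-1H-indole
Product: 2 1-(6-bromo-1H-indol-3-yl)ethan-1-one (3-acetyl-6-bromoindole)
Conditions: Et2AlCl (1.5 equiv), CH2Cl2, 0 °C, 30 min; then AcCl (1.5 equiv), 0 °C, 2 h; pH 7 buffer work-up
Reagents that add atoms: acetyl chloride, CC(=O)Cl
Why: Friedel–Crafts acylation of the N-unprotected indole at its most nucleophilic position C3, with Et2AlCl acting as a mild Lewis acid and HCl scavenger so that neither N-acylation nor acid-induced oligomerisation competes; no stereocentre is formed.

Step 2
Reactants: 2 1-(6-bromo-1H-indol-3-yl)ethan-1-one; 3 6-bromo-1H-indole-3-carbaldehyde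
Product: 5 nortopsentin A, via indolylglyoxal 4 (not isolated)
Conditions: (i) I2 (0.3 equiv), DMSO, 100 °C, 3 h, N2 sweep; (ii) cooled solution added over 3 h to 3 (2 equiv), NH4OAc (10 equiv), MeOH, 40 °C, then 12 h
Reagents that add atoms: ammonium acetate, CC(=O)[O-].[NH4+]
Why: Proposed new method: an iodine-catalysed Kornblum oxidation (enol iodination, displacement of iodide by DMSO, loss of Me2S, re-oxidation of HI by DMSO) turns the acetyl group of 2 into glyoxal 4, whose two carbonyl carbons then condense with two molecules of ammonia and with the carbonyl carbon of 3 (imine and aminal formation, 5-exo-trig ring closure, loss of three molecules of water, aromatisation) to forge all four imidazole C–N bonds in a cross-selective Debus–Radziszewski annulation, the slow feed of 4 (held as its methanol hemiacetal) into excess 3 and ammonia keeping the second-order self-condensation of 4 to a 2-acylimidazole below the cross-reaction; the closest known reaction type is the Debus–Radziszewski synthesis of 2,4(5)-diarylimidazoles from arylglyoxals, aryl aldehydes and NH4OAc, proposed here for the first time as a telescoped sequence on two N-unprotected, weakly electrophilic 3-indolyl carbonyl partners; no stereocentre is formed.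

**Compound list**
1 | 6-bromo-1H-indole | Brc1ccc2cc[nH]c2c1 | starting material
2 | 1-(6-bromo-1H-indol-3-yl)ethan-1-one | CC(=O)c1c[nH]c2cc(Br)ccc12 | intermediate
3 | 6-bromo-1H-indole-3-carbaldehyde | O=Cc1c[nH]c2cc(Br)ccc12 | starting material
4 | 2-(6-bromo-1H-indol-3-yl)-2-oxoacetaldehyde (indolylglyoxal) | O=CC(=O)c1c[nH]c2cc(Br)ccc12 | intermediate
5 | nortopsentin A, 6-bromo-3-[2-(6-bromo-1H-indol-3-yl)-1H-imidazol-4-yl]-1H-indole | Brc1ccc2c(-c3c[nH]c(-c4c[nH]c5cc(Br)ccc45)n3)c[nH]c2c1 | target

**Totals and risks**

Total step count: 2. Longest linear sequence: 2 (1 → 2 → 5).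

The route has only two steps, so the ranking takes the two stages of step 2 separately.

1. Step 2, stage (ii), the cross-annulation (the proposed new step). Aldehyde 3 is a vinylogous formamide and a poor electrophile, so 4 may instead condense with itself to a 2-acylimidazole, and residual iodine may turn some 3 into the nitrile. The fallback uses known chemistry, sets out from 2 and 3, and comes back to the route at 5. Ketone 2 is α-brominated (CuBr2, EtOAc/CHCl3, reflux) to 2-bromo-1-(6-bromo-1H-indol-3-yl)ethan-1-one F1. Aldehyde 3 is heated with NH2OH·HCl and HCO2Na in HCO2H, which gives (E)-6-bromo-1H-indole-3-carbaldehyde oxime F2 (not isolated) and dehydrates it to 6-bromo-1H-indole-3-carbonitrile F3. F3 is treated with MeAl(Cl)NH2 (from AlMe3 and NH4Cl, toluene, 80 °C) and then HCl in MeOH to give 6-bromo-1H-indole-3-carboximidamide hydrochloride F4. F1 and F4 are condensed (KHCO3, THF/H2O, reflux) to 5. This is the classical amidine/α-haloketone imidazole synthesis, and it still closes the ring through C–N bonds only.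

2. Step 2, stage (i), oxidation of 2 to 4. The carbonyl of a 3-acylindole is deactivated, so enol iodination and the Kornblum displacement may be slow, and over-oxidation to the glyoxylic acid or incorporation of sulfur from DMSO may compete. The fallback sets out from 1 and comes back at 4. Indole 1 is acylated with oxalyl chloride (Et2O, 0 °C, no Lewis acid) to 2-(6-bromo-1H-indol-3-yl)-2-oxoacetyl chloride F5, which is reduced with Bu3SnH (EtOAc, rt) to 4. The solution of 4 is then fed into stage (ii) as written.

3. Step 1, C3 acetylation. Possible problems are N-acylation, diacylation or incomplete conversion with the moisture-sensitive aluminium reagent. The fallback sets out from 1 and comes back at 2. It is a Vilsmeier–Haack acetylation: N,N-dimethylacetamide and POCl3 (0 → 85 °C) give the iminium salt N-[1-(6-bromo-1H-indol-3-yl)ethylidene]-N-methylmethanaminium chloride F6, which aqueous NaOH hydrolyses to 2.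

**Further compounds**
F1 | step 2 | 2-bromo-1-(6-bromo-1H-indol-3-yl)ethan-1-one | O=C(CBr)c1c[nH]c2cc(Br)ccc12
F2 | step 2 | (E)-6-bromo-1H-indole-3-carbaldehyde oxime | O/N=C/c1c[nH]c2cc(Br)ccc12
F3 | step 2 | 6-bromo-1H-indole-3-carbonitrile | N#Cc1c[nH]c2cc(Br)ccc12
F4 | step 2 | 6-bromo-1H-indole-3-carboximidamide hydrochloride | Cl.N=C(N)c1c[nH]c2cc(Br)ccc12
F5 | step 2 | 2-(6-bromo-1H-indol-3-yl)-2-oxoacetyl chloride | O=C(Cl)C(=O)c1c[nH]c2cc(Br)ccc12
F6 | step 1 | N-[1-(6-bromo-1H-indol-3-yl)ethylidene]-N-methylmethanaminium chloride | CC(=[N+](C)C)c1c[nH]c2cc(Br)ccc12.[Cl-]
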